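**Assumptions**
- 3,4,5-Trimethoxyphenylmagnesium bromide (5) is bought as a ~0.5 M THF solution, so it is a starting material and no step is needed to make it.
- The (R)-diarylprolinol silyl ether gives the syn (2S,3S) adduct with 1-nitropropene. The addition is also syn-selective with nitrostyrene, where the appropriate catalyst enantiomer furnishes the (2R,3S) adduct.
- The all-trans 2,5-diaryl-3,4-dimethyltetrahydrofuran is the thermodynamic isomer and is the relative configuration of the target. Its SMILES corresponds to (2S,3S,4S,5S).

## Retrosynthetic overview
1. The target is all-trans 2,5-diaryl-3,4-dimethyl-THF. It comes from C-arylation of 2-aryl-3,4-dimethyl-THF lactol 7 with veratrole (8) in Step 4. This closes no ring. It forms the last C–C bond and sets the two benzylic centres by thermodynamic control.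
2. Lactol 7 is the cyclic form of a γ-hydroxy aldehyde. That aldehyde comes from oxidative Nef conversion of the CH2NO2 group of γ-nitro alcohol 6, and the THF ring closes spontaneously in Step 3.
3. Nitro alcohol 6 comes from addition of 3,4,5-trimethoxyphenyl-MgBr (5) to (2S,3S)-2,3-dimethyl-4-nitrobutanal (4).
4. Nitroaldehyde 4 comes from one enamine-catalysed Michael addition of propanal to (E)-1-nitropropene. This sets both methyl stereocentres (syn, which becomes trans in the ring).

## Route

**Step 1**
Reactants: 1 propanal; 2 (E)-1-nitropropene; catalyst 3 (R)-α,α-diphenylprolinol TMS ether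
Product: 4 (2S,3S)-2,3-dimethyl-4-nitrobutanal
Conditions: 3 (10 mol %), PhCO2H (10 mol %), toluene, 0 °C, 16 h; quick SiO2 filtration, use at once
Reagents that add atoms: none
Why: Hayashi–Jørgensen enamine Michael addition. The bulky silyl ether shields one face of the (E)-s-trans enamine, and the nitroalkene approaches through a synclinal (Seebach) transition state. This gives the syn adduct, which becomes the trans-3,4-dimethyl pair in the ring, so both methyl stereocentres are set catalytically.

**Step 2**
Reactants: 4; 5 (3,4,5-trimethoxyphenylmagnesium bromide)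
Product: 6 (2S,3S)-2,3-dimethyl-4-nitro-1-(3,4,5-trimethoxyphenyl)butan-1-ol (mixture of C1 epimers)
Conditions: 5 (2.5 equiv), THF, −78 → −20 °C, 2 h; then aq. NH4Cl
Reagents that add atoms: 5, COc1cc([Mg]Br)cc(OC)c1OC (supplies the 3,4,5-trimethoxyphenyl group; already listed as a reactant)
Why: Grignard 1,2-addition to the aldehyde. The first equivalent of 5 deprotonates the nitroalkane to the Mg nitronate, which is stable at low temperature, and the second adds to the aldehyde. The new carbinol is an epimeric mixture. That is harmless because the carbinol carbon is re-set thermodynamically in Step 4, and the methyl stereocentres are untouched.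

**Step 3**
Reactants: 6
Product: 7 (3S,4S)-3,4-dimethyl-5-(3,4,5-trimethoxyphenyl)oxolan-2-ol (cyclic hemiacetal of 4-hydroxy-2,3-dimethyl-4-(3,4,5-trimethoxyphenyl)butanal; mixture of anomers and C5 epimers)
Conditions: (i) NaOMe, MeOH, 0 °C, then concentrate; (ii) Oxone, NaHCO3, THF/H2O, 0 °C, 1 h
Reagents that add atoms: Oxone, [K+].OOS(=O)(=O)[O-]; water, O (source of the carbonyl oxygen)
Why: Oxidative Nef reaction of the nitronate converts CH2NO2 to CHO. The γ-hydroxy aldehyde closes spontaneously to the five-membered lactol, which forms the THF ring. Any epimerisation α to the aldehyde is self-correcting, because trans-3,4-dimethyl is the thermodynamic arrangement. The C4 methyl centre, next to the benzylic carbon, is not touched.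

**Step 4**
Reactants: 7; 8 (veratrole, 1,2-dimethoxybenzene)
Product: 9 (2S,3S,4S,5S)-2-(3,4-dimethoxyphenyl)-3,4-dimethyl-5-(3,4,5-trimethoxyphenyl)tetrahydrofuran, 5-methoxygalbelgin
Conditions: 8 (3 equiv), TMSOTf (30 mol %), CH2Cl2, −40 → 0 °C, 3 h; then TfOH (5 mol %), 23 °C, 4 h, same pot; quench Et3N, aq. NaHCO3
Reagents that add atoms: 8, COc1ccccc1OC (supplies the 3,4-dimethoxyphenyl group; water is lost)
Why: Proposed new method: Lewis-acid ionisation of lactol 7 gives a 2,3-disubstituted THF oxocarbenium ion, and veratrole attacks para to one OMe to give the 3,4-dimethoxyphenyl group. Attack anti to the adjacent C3 methyl is sterically preferred. The Brønsted acid then reversibly ionises the benzylic C–O bonds, which are p-alkoxybenzylic, so both aryl-bearing centres equilibrate to the all-trans isomer, the thermodynamic sink. The methyl stereocentres are not ionised and stay fixed. The closest known reactions are Friedel–Crafts C-arylation of furanose lactols (C-aryl glycoside synthesis) and acid epimerisation of 2,5-diaryl-THF lignans. The new feature is using them together on a 2-aryl-3,4-dialkyl lactol to build the lignan core in one operation.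

## Compound list
1 | propanal | CCC=O | starting material
2 | (E)-1-nitroprop-1-ene | C/C=C/[N+](=O)[O-] | starting material
3 | (R)-α,α-diphenylprolinol trimethylsilyl ether | C[Si](C)(C)OC(c1ccccc1)(c1ccccc1)[C@H]1CCCN1 | starting material (catalyst)
4 | (2S,3S)-2,3-dimethyl-4-nitrobutanal | O=C[C@@H](C)[C@H](C)C[N+](=O)[O-] | intermediate
5 | 3,4,5-trimethoxyphenylmagnesium bromide | COc1cc([Mg]Br)cc(OC)c1OC | starting material
6 | (2S,3S)-2,3-dimethyl-4-nitro-1-(3,4,5-trimethoxyphenyl)butan-1-ol (C1 epimers) | COc1cc(C(O)[C@@H](C)[C@H](C)C[N+](=O)[O-])cc(OC)c1OC | intermediate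
7 | (3S,4S)-3,4-dimethyl-5-(3,4,5-trimethoxyphenyl)oxolan-2-ol (C2/C5 unspecified) | COc1cc(C2OC(O)[C@@H](C)[C@@H]2C)cc(OC)c1OC | intermediate
8 | 1,2-dimethoxybenzene (veratrole) | COc1ccccc1OC | starting material
9 | 5-methoxygalbelgin, (2S,3S,4S,5S)-2-(3,4-dimethoxyphenyl)-3,4-dimethyl-5-(3,4,5-trimethoxyphenyl)tetrahydrofuran | COc1ccc([C@H]2O[C@H](c3cc(OC)c(OC)c(OC)c3)[C@@H](C)[C@@H]2C)cc1OC | target

**Total steps:** 4
**Longest linear sequence:** 4 steps (1 → 2 → 3 → 4)

## Three steps most likely to fail
1. **Step 4 (proposed new step).** The risks are a poor C2/C5 epimer ratio, ring-opening or over-arylation by excess veratrole, and oligomerisation through the electron-rich trimethoxyphenyl ring. Fallback (known chemistry): add 3,4-dimethoxyphenylmagnesium bromide to lactol 7 to give the 1,4-diaryl-2,3-dimethylbutane-1,4-diol, then cyclodehydrate with TsOH to the thermodynamic all-trans THF, as in classical galbelgin-type syntheses.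
2. **Step 2.** The acidic nitroalkane consumes Grignard reagent, the aldehyde α-centre can epimerise or undergo retro-Michael fragmentation, and the carbinol dr is poor. Fallback: protect the aldehyde of 4 as the 1,3-dioxolane, carry out the Nef reaction to the new aldehyde, add 5 to it, then remove the acetal with aqueous acid. This gives the same lactol 7 because the (S,S)-dimethyl skeleton is C2-symmetric.
3. **Step 1.** 1-Nitropropene polymerises readily, and an alkyl nitroalkene may give lower dr and ee than nitrostyrene. Fallback: Evans N-propionyl oxazolidinone enolate oxidative homocoupling, using the auxiliary enantiomer that gives the C2-symmetric (S,S)-2,3-dimethylsuccinyl bis-imide. Reduce to (S,S)-2,3-dimethylbutane-1,4-diol and mono-oxidise (TEMPO/PhI(OAc)2) to the 3,4-dimethyl lactol. Add 5 to the lactol to give the 1-aryl-2,3-dimethylbutane-1,4-diol, then oxidise the primary alcohol selectively (TEMPO) to give lactol 7.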